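The rate constants stand for no real mixture.

A salt charge above the substrate charge invites the reading that a flask must run to full turnover of its substrate, and this is the trap here.

substrate 0.20 mM (fed, over 20 s); salt in the second phase 0.220 mM; spent carrier 10 µM; time 1.0 h; volume of the second phase over the first 2.0

    spent carrier + salt in the second phase ⇌ fresh carrier + spent salt in the second phase (K1 = 0.19, k1 = 3600 M⁻¹ s⁻¹)
    substrate + fresh carrier ⇌ product + spent carrier (K2 = 30, k2 = 11000 M⁻¹ s⁻¹)
    2 fresh carrier ⇌ resting dimer, settled at all times (K3 = 1.4 × 10⁵ M⁻¹)

1. the state of affairs at 1.0 h: stopped, and by what, or still going (forward and back rates have come level / all of the substrate has reacted / no working catalyst is left / the salt in the second phase has run out first / it is still moving)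
2. conversion of substrate at 1.0 h
3. amount of product at 1.0 h, in percent of the substrate charged

- a step written with two of one species runs at k times the square of its concentration and takes two of it each time
- in the second phase: salt in the second phase, spent salt in the second phase; everything else is in the first
- charges count per volume of the first phase; a concentration in a rate is the amount of a species over the volume of its own phase; every rate counts per litre of the first phase
- the reaction counts as stopped when no species that holds the substrate changes by six tenths of a point or more over the second half of the time
- run time (flask): 1.0 h

In this flask the salt in the second phase stands at 1.10 of the substrate charge. The first two steps add up to substrate + salt ⇌ product + spent salt, with the carrier cancelling. The product of their constants, the round-trip constant 5.70, favours the right side. Enough salt and a favourable constant seem to promise full conversion, yet the reckoning gives less.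

Let x be the fraction of the substrate charge turned over. The carrier charge is 5.00% of the substrate charge, so its holdings are neglected, and the salt loses the same x, counted in substrate charges. Both salt forms lie in the second phase, so its volume cancels from their ratio. The balance then says that the square of x, over the substrate fraction left times the salt fraction left, equals the round-trip constant. Both remainders shrink as x grows, so the ratio reaches 5.70 before x reaches the whole substrate charge. Solving gives 73.7%, for conversion and for product alike.

With the carrier held at its charge and the way back not counted, the salt falls pseudo-first-order by the forward run of the first step with a time of 0.926 min, much shorter than the 1.0 h allowed, so balance is expected by then, with substrate and salt both present.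

The forecast says forward and back rates have come level, with conversion 73.5% and product 73.5%, “with substrate and salt both still present and the catalyst only slightly tied up as dimer”.

The flask gives forward and back rates have come level, with conversion 73.5% and product 73.5%. With the other amounts and the time held, the product answer has moved by 5 points at 0.231 mM of substrate, the nearest such charge above the present one, so at that charge the forecast's figure stands 5 points off. In the neighbour charged with 0.50 mM of substrate, salt stands at 0.440 of the substrate charge, and the round-trip constant 5.70 gives 39.5%; at 1.0 h that neighbour holds 39.4% as product.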